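Ring positions used below: O1, O2, C3, C4, C4a, O5, C6(=O), C7, C7a of the furo[3,2-c][1,2]dioxin-6-one; the chain on C3 is C1'–C16'.

- **Cuts:** C9'=C10' (olefination), then C4–C4a together with O1–C7a (the 1,2-dioxane ring), then O2–C3 (epoxide perhydrolysis) and C1'–C2' (Grignard opening).
- **Forward order:** a C9 chain is joined to (S)-2-methylglycidol, and the tertiary hydroperoxide and its CH2I arm are made. The lactone ring enters ready-made as α-angelica lactone and the 1,2-dioxane ring is closed onto it in one operation. Ozonolysis and Horner–Wadsworth–Emmons olefination finish the (E,E,E)-triene.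
- **Enabling feature:** C4a (bearing CH3 and O5) and C7a are the γ- and β-carbons of a butenolide. Its aromatic 5-methylfuran-2-olate captures at C4a a radical generated at the neopentyl-type C4, and the butenolide so formed accepts the peroxide oxygen O1 at C7a.
- **Stereochemistry:** C3 from (S)-2-methylglycidol through SN2 perhydrolysis with inversion; C4a from a chiral ammonium ion pair in the key step; C7a from the cis ring fusion forced by the tether; alkene geometry from (2E,4E)-hepta-2,4-dienal and an E-selective olefination.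

Key step: step 7

Remark: the sense of induction of the cinchona-derived salt in step 7 cannot be predicted with certainty; the pseudoenantiomer that favours the 4aS epimer is meant.

Step 1
Reactants: 1 (S)-2-methylglycidol
Product: 2 [(2R)-2-methyloxiran-2-yl]methyl 4-methylbenzenesulfonate
Conditions: TsCl, Et3N, DMAP (cat.), CH2Cl2, 0 °C
Reagents that add atoms: p-toluenesulfonyl chloride, Cc1ccc(cc1)S(=O)(=O)Cl
Why: O-sulfonylation of the primary alcohol leaves the epoxide and its stereocentre untouched and turns the CH2OH arm into the leaving group needed in step 3.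

Step 2
Reactants: 3 9-bromonon-1-ene
Product: 4 non-8-en-1-ylmagnesium bromide (THF solution)
Conditions: Mg, I2 (cat.), THF, 20–40 °C
Reagents that add atoms: magnesium, [Mg]
Why: Magnesium inserts into the primary C–Br bond (Grignard reagent formation) and the remote terminal alkene is inert.

Step 3
Reactants: 2 [(2R)-2-methyloxiran-2-yl]methyl 4-methylbenzenesulfonate; 4 non-8-en-1-ylmagnesium bromide
Product: 6 (2R)-2-(dec-9-en-1-yl)-2-methyloxirane, via hydroxy tosylate 5 (not isolated)
Conditions: CuI (10 mol%), THF, −40 → −20 °C; then 2 M NaOH (aq.), 20 °C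
Reagents that add atoms: none
Why: Copper-catalysed Grignard opening should occur at the unhindered epoxide CH2 and not at the neopentyl-type CH2OTs, and the tertiary alkoxide then displaces tosylate (3-exo-tet) to give the transposed epoxide, so the stereocentre of 2 is carried over without any bond to it being broken.

Step 4
Reactants: 6 (2R)-2-(dec-9-en-1-yl)-2-methyloxirane
Product: 7 (2S)-2-hydroperoxy-2-methyldodec-11-en-1-ol
Conditions: H2O2 (dried ethereal solution, 10 equiv), H3PMo12O40 (5 mol%), Et2O, 20 °C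
Reagents that add atoms: hydrogen peroxide, OO
Why: Acid-catalysed perhydrolysis of a 2,2-disubstituted epoxide opens the C–O bond at the tertiary carbon by backside attack of H2O2, so the peroxide-bearing stereocentre (C3 of the target) is set with inversion from that of 6.

Step 5
Reactants: 7 (2S)-2-hydroperoxy-2-methyldodec-11-en-1-ol
Product: 8 (2S)-2-methyl-2-[(triethylsilyl)peroxy]dodec-11-en-1-ol
Conditions: Et3SiCl (1.05 equiv), imidazole, CH2Cl2, −40 °C
Reagents that add atoms: chlorotriethylsilane, CC[Si](CC)(CC)Cl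
Why: The hydroperoxide OH is more acidic and more nucleophilic (α-effect) than the neopentyl-type primary alcohol, so one equivalent of Et3SiCl should silylate it selectively (silyl peroxide formation).

Step 6
Reactants: 8 (2S)-2-methyl-2-[(triethylsilyl)peroxy]dodec-11-en-1-ol
Product: 10 triethyl{[(2S)-1-iodo-2-methyldodec-11-en-2-yl]peroxy}silane, via primary triflate 9 (not isolated)
Conditions: Tf2O, 2,6-lutidine, CH2Cl2, −78 °C; then Bu4NI, −78 → 20 °C
Reagents that add atoms: tetrabutylammonium iodide, CCCC[N+](CCCC)(CCCC)CCCC.[I-]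
Why: A primary triflate carrying a β-peroxy group cannot ionise, so iodide should displace it by SN2 even at this neopentyl-type carbon, and no phosphine that could reduce the O–O bond is involved.

Step 7
Reactants: 10 triethyl{[(2S)-1-iodo-2-methyldodec-11-en-2-yl]peroxy}silane; 11 α-angelica lactone (5-methylfuran-2(3H)-one)
Product: 14 (3S,4aS,7aS)-3-(dec-9-en-1-yl)-3,4a-dimethyl-3,4,4a,7a-tetrahydrofuro[3,2-c][1,2]dioxin-6(7H)-one (cis-fused 1,2-dioxane/γ-lactone), via iodo hydroperoxide 12 (not isolated), via butenolide hydroperoxide 13 (not isolated)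
Conditions: 11 (2.5 equiv), CsF (3 equiv), N-(9-anthracenylmethyl)-O-allylcinchoninium or -cinchonidinium bromide (10 mol%; the pseudoenantiomer that gives the 4aS epimer), PhCl, 365 nm LED, 0 °C, argon (O2-free)
Reagents that add atoms: none
Why: Proposed new method: fluoride strips Et3Si from 10 (peroxide anion of 12) and deprotonates 11 to the aromatic 5-methylfuran-2-olate, whose photoexcited ion pair with the chiral ammonium cation reduces the C–I bond; the primary radical at the neopentyl-type C4 is captured by the furanolate at its methyl-bearing carbon, the resulting butenolide radical anion hands its electron to the next C–I bond (SRN1 chain), and the peroxide anion then adds to the β-carbon of the new butenolide, so C4–C4a and O1–C7a form in one operation without any SN2 step at the hindered CH2. Closest known reaction types are the photostimulated SRN1 alkylation of enolates by neopentyl iodides, the light-driven enantioselective alkylation of chiral ammonium enolates by alkyl iodides under phase transfer, and the base-mediated intramolecular oxa-Michael addition of hydroperoxides to butenolides. The 1,2-dioxane ring closes 6-exo-trig; the lactone ring is already present in 11. C3 is carried over from 10, C4a is set by the cinchona-derived cation shielding one face of the planar furanolate during radical capture, and C7a follows from C4a because the short tether can deliver O1 only to the alkene face that gives the cis-fused bicycle. The step needs coupling at the γ-carbon (only there is the adduct a conjugated, low-lying radical anion), electron transfer to C–I and not to O–O (as its anion the peroxide is a poor acceptor and cannot expel an oxygen radical to form an epoxide), and ring closure ahead of intermolecular epoxidation (six-membered transition state).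

Step 8
Reactants: 14 (3S,4aS,7aS)-3-(dec-9-en-1-yl)-3,4a-dimethyl-3,4,4a,7a-tetrahydrofuro[3,2-c][1,2]dioxin-6(7H)-one
Product: 15 9-[(3S,4aS,7aS)-3,4a-dimethyl-6-oxohexahydrofuro[3,2-c][1,2]dioxin-3-yl]nonanal
Conditions: O3, CH2Cl2, −78 °C; then Me2S, −78 → 20 °C
Reagents that add atoms: ozone, [O-][O+]=O
Why: Ozonolysis with Me2S work-up cleaves the terminal alkene to the aldehyde, and dialkyl peroxides and lactones are inert to ozone and to Me2S.

Step 9
Reactants: 16 (2E,4E)-hepta-2,4-dienal
Product: 17 (2E,4E)-hepta-2,4-dien-1-ol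
Conditions: NaBH4, CeCl3·7H2O, MeOH, 0 °C
Reagents that add atoms: none
Why: Luche reduction is 1,2-selective and keeps both E double bonds.

Step 10
Reactants: 17 (2E,4E)-hepta-2,4-dien-1-ol
Product: 18 (2E,4E)-1-bromohepta-2,4-diene
Conditions: PBr3, Et2O, −10 °C
Reagents that add atoms: phosphorus tribromide, BrP(Br)Br
Why: PBr3 converts the primary allylic alcohol into the bromide at low temperature and should retain the E,E geometry.

Step 11
Reactants: 18 (2E,4E)-1-bromohepta-2,4-diene
Product: 19 diethyl [(2E,4E)-hepta-2,4-dien-1-yl]phosphonate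
Conditions: P(OEt)3 (neat), 120 °C
Reagents that add atoms: triethyl phosphite, CCOP(OCC)OCC
Why: Michaelis–Arbuzov reaction of the primary allylic bromide with triethyl phosphite gives the phosphonate.

Step 12
Reactants: 15 9-[(3S,4aS,7aS)-3,4a-dimethyl-6-oxohexahydrofuro[3,2-c][1,2]dioxin-3-yl]nonanal; 19 diethyl [(2E,4E)-hepta-2,4-dien-1-yl]phosphonate
Product: 20 (3S,4aS,7aS)-3-[(9E,11E,13E)-hexadeca-9,11,13-trien-1-yl]-3,4a-dimethyl-3,4,4a,7a-tetrahydrofuro[3,2-c][1,2]dioxin-6(7H)-one
Conditions: 19, LiN(SiMe3)2, THF, −78 °C; then 15, −78 → 0 °C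
Reagents that add atoms: none
Why: Horner–Wadsworth–Emmons olefination with the preformed lithium anion of an allylic phosphonate should give the new disubstituted double bond mainly as the E isomer, the anion adding to the aldehyde at −78 °C faster than it can deprotonate the lactone.

Compound list
1 | (S)-2-methylglycidol, [(2S)-2-methyloxiran-2-yl]methanol | C1O[C@@]1(C)CO | starting material
2 | [(2R)-2-methyloxiran-2-yl]methyl 4-methylbenzenesulfonate | C1O[C@@]1(C)COS(=O)(=O)c2ccc(C)cc2 | intermediate
3 | 9-bromonon-1-ene | C=CCCCCCCCBr | starting material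
4 | non-8-en-1-ylmagnesium bromide | C=CCCCCCCC[Mg]Br | intermediate
5 | (2R)-2-hydroxy-2-methyldodec-11-en-1-yl 4-methylbenzenesulfonate (bromomagnesium alkoxide in the flask) | C=CCCCCCCCC[C@](O)(C)COS(=O)(=O)c1ccc(C)cc1 | intermediate
6 | (2R)-2-(dec-9-en-1-yl)-2-methyloxirane | C=CCCCCCCCC[C@]1(C)CO1 | intermediate
7 | (2S)-2-hydroperoxy-2-methyldodec-11-en-1-ol | C=CCCCCCCCC[C@@](OO)(C)CO | intermediate
8 | (2S)-2-methyl-2-[(triethylsilyl)peroxy]dodec-11-en-1-ol | C=CCCCCCCCC[C@@](OO[Si](CC)(CC)CC)(C)CO | intermediate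
9 | (2S)-2-methyl-2-[(triethylsilyl)peroxy]dodec-11-en-1-yl trifluoromethanesulfonate | C=CCCCCCCCC[C@@](OO[Si](CC)(CC)CC)(C)COS(=O)(=O)C(F)(F)F | intermediate
10 | triethyl{[(2S)-1-iodo-2-methyldodec-11-en-2-yl]peroxy}silane | C=CCCCCCCCC[C@@](OO[Si](CC)(CC)CC)(C)CI | intermediate
11 | α-angelica lactone, 5-methylfuran-2(3H)-one | CC1=CCC(=O)O1 | starting material
12 | (2S)-2-hydroperoxy-1-iodo-2-methyldodec-11-ene (peroxide anion in the flask) | C=CCCCCCCCC[C@@](OO)(C)CI | intermediate
13 | (5S)-5-[(2S)-2-hydroperoxy-2-methyldodec-11-en-1-yl]-5-methylfuran-2(5H)-one | C=CCCCCCCCC[C@@](OO)(C)C[C@]1(C)OC(=O)C=C1 | intermediate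
14 | (3S,4aS,7aS)-3-(dec-9-en-1-yl)-3,4a-dimethyl-3,4,4a,7a-tetrahydrofuro[3,2-c][1,2]dioxin-6(7H)-one | C=CCCCCCCCC[C@@]1(C)C[C@]2(C)OC(=O)C[C@@H]2OO1 | intermediate
15 | 9-[(3S,4aS,7aS)-3,4a-dimethyl-6-oxohexahydrofuro[3,2-c][1,2]dioxin-3-yl]nonanal | O=CCCCCCCCC[C@@]1(C)C[C@]2(C)OC(=O)C[C@@H]2OO1 | intermediate
16 | (2E,4E)-hepta-2,4-dienal | CC/C=C/C=C/C=O | starting material
17 | (2E,4E)-hepta-2,4-dien-1-ol | CC/C=C/C=C/CO | intermediate
18 | (2E,4E)-1-bromohepta-2,4-diene | CC/C=C/C=C/CBr | intermediate
19 | diethyl [(2E,4E)-hepta-2,4-dien-1-yl]phosphonate | CC/C=C/C=C/CP(=O)(OCC)OCC | intermediate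
20 | (3S,4aS,7aS)-3-[(9E,11E,13E)-hexadeca-9,11,13-trien-1-yl]-3,4a-dimethyl-3,4,4a,7a-tetrahydrofuro[3,2-c][1,2]dioxin-6(7H)-one | CC/C=C/C=C/C=C/CCCCCCCC[C@@]1(C)C[C@]2(C)OC(=O)C[C@@H]2OO1 | target

Total step count: 12. Longest linear sequence: 8 steps (1, 3, 4, 5, 6, 7, 8, 12).

Steps most likely to fail

1. Step 7 (proposed new method). The radical chain may not be sustained if electron transfer to the C–I bond is slow. The β-peroxy radical may fragment to the alkene before it is captured. The peroxide anion may close onto the CH2I carbon (4-exo-tet). Facial control at C4a by the ion pair may be weak.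
Fallback by known chemistry, from 8 back to 14: 8 is oxidised (Parikh–Doering oxidation, SO3·pyridine, DMSO, iPr2NEt) to (2S)-2-methyl-2-[(triethylsilyl)peroxy]dodec-11-enal F1. 11 is silylated (Me3SiCl, Et3N) to trimethyl[(5-methylfuran-2-yl)oxy]silane F2. Vinylogous Mukaiyama aldol addition of F2 to F1 (BF3·OEt2, CH2Cl2, −78 °C) should give the γ-adduct (5R)-5-{(2S)-1-hydroxy-2-methyl-2-[(triethylsilyl)peroxy]dodec-11-en-1-yl}-5-methylfuran-2(5H)-one F3 (carbinol epimers); its epimer at the butenolide carbon would have to be removed by chromatography. Bu4NF followed by Et2NH in CF3CH2OH frees the hydroperoxide and closes the dioxane ring by oxa-Michael addition, giving (3S,4aS,7aS)-3-(dec-9-en-1-yl)-4-hydroxy-3,4a-dimethyl-3,4,4a,7a-tetrahydrofuro[3,2-c][1,2]dioxin-6(7H)-one F4. The alcohol is converted with 1,1'-thiocarbonyldiimidazole into O-[(3S,4aS,7aS)-3-(dec-9-en-1-yl)-3,4a-dimethyl-6-oxohexahydrofuro[3,2-c][1,2]dioxin-4-yl] 1H-imidazole-1-carbothioate F5. Barton–McCombie deoxygenation (Bu3SnH, AIBN, catalytic PhSeSePh as fast hydrogen donor so that the β-peroxy radical is quenched before it can close to an epoxide) returns to 14.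

2. Step 6. Substitution at the neopentyl-type carbon may be too slow, and the neighbouring peroxide oxygen may take part, leading to ring closure or rearrangement instead of iodide entry.
Fallback, from 6 back to 10 (it also bypasses steps 4 and 5): ring expansion of 6 with dimethylsulfoxonium methylide (Me3S(O)I, KOC(CH3)3, tert-butanol, 50 °C, Corey–Chaykovsky type) should give (2R)-2-(dec-9-en-1-yl)-2-methyloxetane F6. Lewis-acid-mediated opening by H2O2 (Me3SiOTf, Et2O, −78 °C) at the tertiary carbon with inversion gives (3S)-3-hydroperoxy-3-methyltridec-12-en-1-ol F7. Selective silylation as in step 5 gives (3S)-3-methyl-3-[(triethylsilyl)peroxy]tridec-12-en-1-ol F8. Oxidation of the unhindered primary alcohol (TEMPO, PhI(OAc)2, MeCN/H2O) gives (3S)-3-methyl-3-[(triethylsilyl)peroxy]tridec-12-enoic acid F9. Radical iododecarboxylation (PhI(OAc)2, I2, hν, Hunsdiecker type) then places iodine on the CH2 next to the peroxide carbon without any substitution at a hindered centre and returns to 10.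

3. Step 12. Part of the new double bond may form as the Z isomer, and the strong base may deprotonate the lactone and trigger β-elimination of the peroxide oxygen.
Fallback, from 14 back to 20 (it replaces steps 8 and 12 by an sp2–sp2 coupling under mild base): cross-metathesis of 14 with vinylboronic acid pinacol ester (second-generation Grubbs catalyst, RuCl2(=CHPh)(PCy3)(H2IMes), CH2Cl2, 40 °C) should give 2-[(1E)-10-{(3S,4aS,7aS)-3,4a-dimethyl-6-oxohexahydrofuro[3,2-c][1,2]dioxin-3-yl}dec-1-en-1-yl]-4,4,5,5-tetramethyl-1,3,2-dioxaborolane F10. Takai olefination of commercial (E)-pent-2-enal (CHI3, CrCl2, THF) gives (1E,3E)-1-iodohexa-1,3-diene F11. Suzuki–Miyaura coupling of F10 with F11 (PdCl2(dppf), K3PO4 (aq.), THF, 20 °C) joins the two alkenyl carbons with retention of geometry and gives 20.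

Further compounds
F1 | step 7 | (2S)-2-methyl-2-[(triethylsilyl)peroxy]dodec-11-enal | C=CCCCCCCCC[C@@](OO[Si](CC)(CC)CC)(C)C=O
F2 | step 7 | trimethyl[(5-methylfuran-2-yl)oxy]silane | Cc1ccc(O[Si](C)(C)C)o1
F3 | step 7 | (5R)-5-{(2S)-1-hydroxy-2-methyl-2-[(triethylsilyl)peroxy]dodec-11-en-1-yl}-5-methylfuran-2(5H)-one (carbinol epimers) | C=CCCCCCCCC[C@@](OO[Si](CC)(CC)CC)(C)C(O)[C@]1(C)OC(=O)C=C1
F4 | step 7 | (3S,4aS,7aS)-3-(dec-9-en-1-yl)-4-hydroxy-3,4a-dimethyl-3,4,4a,7a-tetrahydrofuro[3,2-c][1,2]dioxin-6(7H)-one (C4 epimers) | C=CCCCCCCCC[C@@]1(C)C(O)[C@]2(C)OC(=O)C[C@@H]2OO1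
F5 | step 7 | O-[(3S,4aS,7aS)-3-(dec-9-en-1-yl)-3,4a-dimethyl-6-oxohexahydrofuro[3,2-c][1,2]dioxin-4-yl] 1H-imidazole-1-carbothioate (C4 epimers) | C=CCCCCCCCC[C@@]1(C)C(OC(=S)n3ccnc3)[C@]2(C)OC(=O)C[C@@H]2OO1
F6 | step 6 | (2R)-2-(dec-9-en-1-yl)-2-methyloxetane | C=CCCCCCCCC[C@]1(C)CCO1
F7 | step 6 | (3S)-3-hydroperoxy-3-methyltridec-12-en-1-ol | C=CCCCCCCCC[C@@](OO)(C)CCO
F8 | step 6 | (3S)-3-methyl-3-[(triethylsilyl)peroxy]tridec-12-en-1-ol | C=CCCCCCCCC[C@@](OO[Si](CC)(CC)CC)(C)CCO
F9 | step 6 | (3S)-3-methyl-3-[(triethylsilyl)peroxy]tridec-12-enoic acid | C=CCCCCCCCC[C@@](OO[Si](CC)(CC)CC)(C)CC(=O)O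
F10 | step 12 | 2-[(1E)-10-{(3S,4aS,7aS)-3,4a-dimethyl-6-oxohexahydrofuro[3,2-c][1,2]dioxin-3-yl}dec-1-en-1-yl]-4,4,5,5-tetramethyl-1,3,2-dioxaborolane | CC1(C)OB(/C=C/CCCCCCCC[C@@]2(C)C[C@]3(C)OC(=O)C[C@@H]3OO2)OC1(C)C
F11 | step 12 | (1E,3E)-1-iodohexa-1,3-diene | CC/C=C/C=C/I
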